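**Plan**

Numbering follows abscisic acid: ring carbons C1'–C6' (C1' carbinol, C4' ketone, C6' quaternary), C8' is the CH2O on C6', and the side chain is C1–C5.
Cuts: the O8'–acyl ester bond (frees a glutarate half-ester), C3–C4 (Stille), C4–C5 (one-carbon homologation of a lactol), then C5'–C4', C4'–C3' and C2'–C1' in ring C. This leaves a cyclopropanol, CO and propyne.
Enabling feature: O–C1' and C5'H2 stand 1,3 across quaternary C6', which is an opened cyclopropanol (temporary bond C1'–C5'). C4'(=O)–C3'H=C2'(CH3) is CO plus propyne. C8'–O is cis to C5 on the C1'–C6' bond, so O8' and C5 fit into one temporary cis-fused gamma-lactone.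
Forward: cyclopropane ring A and lactone ring B form together (step 2) and the C1' hydroxyl is added. Ring C is built by a carbonylative (3+1+2) annulation that cleaves ring A (step 4). Then ketal on, ring B opened to alkyne plus CH2OH, esterification, hydrostannation, Stille coupling, ketal off.
Stereochemistry: C6' comes from the enantioselective cyclopropanation and C1' is relayed from C6' by the cis ring fusion. The glutarate centre comes from esterase desymmetrisation, 4E from syn hydrostannation and 2Z from anti hydroiodination.

Key step: step 4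

Assumption: Rh2(4R-MPPIM)4 (MPPIM = methyl 1-(3-phenylpropanoyl)-2-oxoimidazolidine-4-carboxylate) is assumed to give the (1S,5R)-cyclopropane lactone; if the sense of induction is opposite, the 4S catalyst is used.

**Step 1**
Reactants: 1 2-methylprop-2-en-1-ol; 2 bromoacetyl bromide
Product: 4 2-methylallyl diazoacetate, via 2-methylallyl bromoacetate 3 (not isolated)
Conditions: NaHCO3, MeCN, 0 °C; then TsNHNHTs, DBU, THF, 0 °C
Reagents that add atoms: N,N'-ditosylhydrazine Cc1ccc(cc1)S(=O)(=O)NNS(=O)(=O)c1ccc(C)cc1
Why: O-acylation, then N-alkylation of ditosylhydrazine by the bromoacetate and base-induced loss of two sulfinate groups, is the standard mild conversion of an alcohol into its diazoacetate.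

**Step 2**
Reactants: 4 2-methylallyl diazoacetate
Product: 5 (1S,5R)-5-methyl-3-oxabicyclo[3.1.0]hexan-2-one
Conditions: Rh2(4R-MPPIM)4 (1 mol %), CH2Cl2, reflux, slow addition of 4
Reagents that add atoms: none
Why: Dirhodium carboxamidate-catalysed intramolecular cyclopropanation of an allylic diazoacetate closes ring A and ring B together, the chiral catalyst choosing the alkene face and so setting C6', while the bicyclo[3.1.0] frame can only be cis-fused.

**Step 3**
Reactants: 5 (1S,5R)-5-methyl-3-oxabicyclo[3.1.0]hexan-2-one
Product: 6 (1R,5S)-1-hydroxy-5-methyl-3-oxabicyclo[3.1.0]hexan-2-one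
Conditions: LiN(i-Pr)2, THF, −78 °C; then 3-phenyl-2-(phenylsulfonyl)oxaziridine, −78 °C; aqueous work-up
Reagents that add atoms: 3-phenyl-2-(phenylsulfonyl)oxaziridine O=S(=O)(N1OC1c1ccccc1)c1ccccc1
Why: This is a Davis oxidation of the lactone enolate, whose carbanion carbon is held by the bicycle so that oxygen can enter only where the hydrogen stood (retention).

**Step 4**
Reactants: 6 (1R,5S)-1-hydroxy-5-methyl-3-oxabicyclo[3.1.0]hexan-2-one; 7 carbon monoxide; 8 propyne
Product: 9 (3aS,7aR)-7a-hydroxy-3a,7-dimethyl-3a,4-dihydro-2-benzofuran-1,5(3H,7aH)-dione (cis-fused hydroxy enone lactone)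
Conditions: [Rh(cod)OH]2 (2.5 mol %), dppp (5 mol %), CO (1 atm), propyne (3 equiv, slow feed), 1,4-dioxane, 60 °C
Reagents that add atoms: none
Why: Proposed new method: the monovalent rhodium alkoxide of 6 should undergo beta-carbon elimination at the less substituted C1'–C5' bond to a primary alkylrhodium homoenolate of the alpha-keto lactone (no beta-hydrogen, C6' being quaternary), CO insertion then makes the acylrhodium (bond C5'–C4'), syn insertion of propyne with the acyl group going to the unsubstituted alkyne carbon gives the (Z)-beta-acylalkenylrhodium, and this adds to the C1' ketone (bond C2'–C1') before the new alkoxide is protonated by the next molecule of 6, so the cycle is redox-neutral and loses no atom. The closest known reaction types are the cobalt-catalysed (3+2) annulation of cyclopropanols with alkynes, which shares every elementary step but the CO insertion, the rhodium-catalysed carbonylative (3+2+1) cycloaddition of alkyne-tethered cyclopropanes, and the acylrhodation of alkynes in carbonylative additions of arylboronic acids. Ring C closes in the 6-exo-trig mode by attack of C2' on the C1' carbonyl carbon, while lactone ring B stays intact. C6' is not touched; C1' becomes planar in the homoenolate and is rebuilt under control of C6', because the alkenylrhodium hangs on the C5' arm and can reach only the ketone face syn to that arm, which allows only the cis-fused bicycle with the hydroxyl cis to the C6' methyl group. The step needs CO insertion to outrun protonolysis and direct alkyne insertion, the stated alkyne orientation, and capture by the ketone ahead of a second CO insertion. The substrate secures these through the unhindered primary C–Rh bond, the steric bias of a terminal alkyne, and a non-enolisable, very electrophilic alpha-keto lactone carbonyl held within reach of rhodium, helped by one atmosphere of CO and a slow feed of propyne.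

**Step 5**
Reactants: 9 cis-fused hydroxy enone lactone
Product: 10 (3aS,7aR)-7a-hydroxy-3a,7-dimethyl-3a,4-dihydro-3H-spiro[2-benzofuran-5,2'-[1,3]dioxolan]-1(7aH)-one (C4' ethylene ketal of 9)
Conditions: HOCH2CH2OH, PPTS, benzene, reflux (Dean–Stark)
Reagents that add atoms: ethane-1,2-diol OCCO
Why: Acid-catalysed ketalisation masks only the C4' carbonyl (the lactone is inert and the alkene has no ring gamma-hydrogen to migrate through), which permits the hydride step and stops the later free 8'-hydroxyl from adding to C2' in an oxa-Michael sense.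

**Step 6**
Reactants: 10 ketal lactone
Product: 11 lactol of 10, (3aS,7aR)-3a,7-dimethyl-3a,4-dihydro-3H-spiro[2-benzofuran-5,2'-[1,3]dioxolane]-1,7a(1H)-diol (both anomers)
Conditions: i-Bu2AlH (2.5 equiv), CH2Cl2, −78 °C; aqueous work-up
Reagents that add atoms: none
Why: After the first equivalent is consumed by the tertiary hydroxyl, half-reduction of a gamma-lactone with i-Bu2AlH at low temperature stops at the aluminium hemiacetal, and the ketal is inert.

**Step 7**
Reactants: 11 lactol
Product: 12 (8R,9S)-8-ethynyl-9-(hydroxymethyl)-7,9-dimethyl-1,4-dioxaspiro[4.5]dec-6-en-8-ol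
Conditions: dimethyl (1-diazo-2-oxopropyl)phosphonate, K2CO3, MeOH, 23 to 40 °C
Reagents that add atoms: dimethyl (1-diazo-2-oxopropyl)phosphonate CC(=O)C(=[N+]=[N-])P(=O)(OC)OC
Why: Ohira–Bestmann (Seyferth–Gilbert) homologation of the open hydroxy aldehyde form of the lactol gives the terminal alkyne and frees the 8'-hydroxymethyl group, which removes temporary ring B without touching C1' or C6'.

**Step 8**
Reactants: 13 dimethyl 3-hydroxy-3-methylpentanedioate
Product: 14 (3S)-3-hydroxy-5-methoxy-3-methyl-5-oxopentanoic acid
Conditions: pig liver esterase, KH2PO4/K2HPO4 buffer pH 7, 25 °C, 1 M NaOH (pH-stat); then HCl to pH 2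
Reagents that add atoms: water O
Why: Carboxylesterase (hydrolase) desymmetrisation of the prochiral diester hydrolyses one enantiotopic ester arm only, which sets the glutarate stereocentre.

**Step 9**
Reactants: 12 alkyne diol; 14 (3S)-half-ester
Product: 15 [(8R,9S)-8-ethynyl-8-hydroxy-7,9-dimethyl-1,4-dioxaspiro[4.5]dec-6-en-9-yl]methyl methyl (3R)-3-hydroxy-3-methylpentanedioate
Conditions: EDC·HCl, DMAP, CH2Cl2, 0 to 23 °C
Reagents that add atoms: none
Why: In this Steglich-type esterification only the primary 8'-hydroxyl is acylated, the tertiary hydroxyls of both partners being too hindered, and the glutarate centre is not involved (its descriptor changes only through the priority rules).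

**Step 10**
Reactants: 15 alkyne ester
Product: 16 {(8R,9S)-8-hydroxy-7,9-dimethyl-8-[(E)-2-(tributylstannyl)ethenyl]-1,4-dioxaspiro[4.5]dec-6-en-9-yl}methyl methyl (3R)-3-hydroxy-3-methylpentanedioate
Conditions: Bu3SnH, PdCl2(PPh3)2 (2 mol %), THF, 0 to 23 °C
Reagents that add atoms: tributyltin hydride CCCC[SnH](CCCC)CCCC
Why: Palladium-catalysed syn hydrostannation of a terminal alkyne next to a fully substituted carbinol carbon places tin on the free terminus and gives the (E)-vinylstannane.

**Step 11**
Reactants: 17 but-2-ynoic acid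
Product: 18 (2Z)-3-iodobut-2-enoic acid
Conditions: NaI, AcOH, 110 °C
Reagents that add atoms: sodium iodide [Na+].[I-]
Why: Conjugate addition of iodide to the alkynoic acid followed by protonation is a net anti hydroiodination and gives the Z isomer.

**Step 12**
Reactants: 16 (E)-vinylstannane; 18 (2Z)-3-iodobut-2-enoic acid
Product: 19 (2Z,4E)-5-[(8R,9S)-8-hydroxy-9-({[(3R)-3-hydroxy-5-methoxy-3-methyl-5-oxopentanoyl]oxy}methyl)-7,9-dimethyl-1,4-dioxaspiro[4.5]dec-6-en-8-yl]-3-methylpenta-2,4-dienoic acid
Conditions: PdCl2(MeCN)2 (5 mol %), DMF, 23 °C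
Reagents that add atoms: none
Why: Stille coupling joins C3 to C4 with retention of both alkene geometries and tolerates the unprotected beta-iodoalkenoic acid, so no ester protection of C1 is needed.

**Step 13**
Reactants: 19 ketal acid
Product: 20 (2Z,4E)-5-[(1R,6S)-1-hydroxy-6-({[(3R)-3-hydroxy-5-methoxy-3-methyl-5-oxopentanoyl]oxy}methyl)-2,6-dimethyl-4-oxocyclohex-2-en-1-yl]-3-methylpenta-2,4-dienoic acid (target)
Conditions: 1 M HCl, THF, 23 °C
Reagents that add atoms: water O
Why: Mild acid hydrolysis cleaves the allylic ketal far faster than the esters, and the enone appears only now, when O8' is acylated and can no longer cyclise onto C2'.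

**Compound list**

1 | 2-methylprop-2-en-1-ol | C=C(C)CO | starting material
2 | bromoacetyl bromide | BrCC(Br)=O | starting material
3 | 2-methylallyl bromoacetate | C=C(C)COC(=O)CBr | intermediate
4 | 2-methylallyl diazoacetate | C=C(C)COC(=O)C=[N+]=[N-] | intermediate
5 | (1S,5R)-5-methyl-3-oxabicyclo[3.1.0]hexan-2-one | O=C1OC[C@]2(C)C[C@H]12 | intermediate
6 | (1R,5S)-1-hydroxy-5-methyl-3-oxabicyclo[3.1.0]hexan-2-one | O=C1OC[C@]2(C)C[C@]12O | intermediate
7 | carbon monoxide | [C-]#[O+] | starting material
8 | propyne | CC#C | starting material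
9 | (3aS,7aR)-7a-hydroxy-3a,7-dimethyl-3a,4-dihydro-2-benzofuran-1,5(3H,7aH)-dione | O=C1OC[C@]2(C)CC(=O)C=C(C)[C@]12O | intermediate
10 | C4' ethylene ketal of 9 | O=C1OC[C@]2(C)CC3(OCCO3)C=C(C)[C@]12O | intermediate
11 | lactol of 10 (both anomers) | OC1OC[C@]2(C)CC3(OCCO3)C=C(C)[C@]12O | intermediate
12 | (8R,9S)-8-ethynyl-9-(hydroxymethyl)-7,9-dimethyl-1,4-dioxaspiro[4.5]dec-6-en-8-ol | OC[C@]1(C)CC2(OCCO2)C=C(C)[C@]1(O)C#C | intermediate
13 | dimethyl 3-hydroxy-3-methylpentanedioate | COC(=O)CC(C)(O)CC(=O)OC | starting material
14 | (3S)-3-hydroxy-5-methoxy-3-methyl-5-oxopentanoic acid | COC(=O)C[C@@](C)(O)CC(=O)O | intermediate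
15 | 8'-O-glutarate ester of 12 | COC(=O)C[C@@](C)(O)CC(=O)OC[C@]1(C)CC2(OCCO2)C=C(C)[C@]1(O)C#C | intermediate
16 | (E)-vinylstannane from 15 | COC(=O)C[C@@](C)(O)CC(=O)OC[C@]1(C)CC2(OCCO2)C=C(C)[C@]1(O)/C=C/[Sn](CCCC)(CCCC)CCCC | intermediate
17 | but-2-ynoic acid | CC#CC(=O)O | starting material
18 | (2Z)-3-iodobut-2-enoic acid | I/C(C)=C\C(=O)O | intermediate
19 | C4' ethylene ketal of the target | COC(=O)C[C@@](C)(O)CC(=O)OC[C@]1(C)CC2(OCCO2)C=C(C)[C@]1(O)/C=C/C(C)=C\C(=O)O | intermediate
20 | target, CNP0274837.1 | COC(=O)C[C@@](C)(O)CC(=O)OC[C@]1(C)CC(=O)C=C(C)[C@]1(O)/C=C/C(C)=C\C(=O)O | target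

**Step count and risks**

Total step count: 13. Longest linear sequence: 11 (steps 1–7, 9, 10, 12, 13).

Most likely to fail:

1. **Step 4 (proposed new method).** Possible failures are premature protonolysis of the alkylrhodium, oligomerisation of the alkyne, reversed orientation of the alkyne insertion, or a second CO insertion before ring closure. The fallback replaces carbonylative catalysis with a stepwise polar and organochromium assembly of known reaction types. It sets out from 6 and comes back at 9.
   - The zinc alkoxide of 6 (Et2Zn, THF) is C-acylated with commercial but-2-ynoyl chloride under PdCl2(PPh3)2 catalysis (acylation of a cyclopropanol-derived homoenolate). This gives (4S)-4-methyl-4-(2-oxopent-3-yn-1-yl)oxolane-2,3-dione F1.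
   - NaI in AcOH adds HI to the ynone in the anti sense to give (4S)-4-[(3Z)-4-iodo-2-oxopent-3-en-1-yl]-4-methyloxolane-2,3-dione F2.
   - CrCl2 with catalytic NiCl2 in DMF (intramolecular Nozaki–Hiyama–Kishi addition to the activated ketone) closes ring C to 9 with the same tether-enforced cis fusion.

2. **Step 3.** Possible failures are sluggish deprotonation of the cyclopropane C–H, self-condensation of the lactone enolate, or addition of the enolate to the sulfonimine by-product. The fallback brings the oxygen in through silicon instead of through an enolate. It sets out from 4 and comes back at 6.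
   - C-silylation of 4 with PhMe2SiOTf and i-Pr2NEt gives 2-methylallyl diazo[dimethyl(phenyl)silyl]acetate F3.
   - The same dirhodium-catalysed intramolecular cyclopropanation, with whichever enantiomer of Rh2(MPPIM)4 is appropriate for F3, gives (1R,5S)-1-[dimethyl(phenyl)silyl]-5-methyl-3-oxabicyclo[3.1.0]hexan-2-one F4.
   - Fleming–Tamao oxidation (KBr, AcOOH, NaOAc) replaces silicon by hydroxyl with retention to give 6.

3. **Step 7.** Possible failures are a reluctant opening of the hindered lactol or a base-induced alpha-ketol shift of the alpha-hydroxy aldehyde before homologation. The fallback gives up the alkyne, hydrostannation and Stille line for an alkene and Heck line. It sets out from 11 and comes back at 19.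
   - Wittig methylenation (Ph3P=CH2, THF) gives (8R,9S)-8-ethenyl-9-(hydroxymethyl)-7,9-dimethyl-1,4-dioxaspiro[4.5]dec-6-en-8-ol F5.
   - Esterification with 14 (EDC·HCl, DMAP) gives [(8R,9S)-8-ethenyl-8-hydroxy-7,9-dimethyl-1,4-dioxaspiro[4.5]dec-6-en-9-yl]methyl methyl (3R)-3-hydroxy-3-methylpentanedioate F6.
   - Heck vinylation of the terminal alkene with 18 (Pd(OAc)2, Ag2CO3, DMF) gives the (2Z,4E)-dienoic acid 19. The carbinol carbon carries no hydrogen, so only the diene can form.

**Further compounds**

F1 | step 4 | (4S)-4-methyl-4-(2-oxopent-3-yn-1-yl)oxolane-2,3-dione | CC#CC(=O)C[C@@]1(C)COC(=O)C1=O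
F2 | step 4 | (4S)-4-[(3Z)-4-iodo-2-oxopent-3-en-1-yl]-4-methyloxolane-2,3-dione | I/C(C)=C\C(=O)C[C@@]1(C)COC(=O)C1=O
F3 | step 3 | 2-methylallyl diazo[dimethyl(phenyl)silyl]acetate | C=C(C)COC(=O)C(=[N+]=[N-])[Si](C)(C)c1ccccc1
F4 | step 3 | (1R,5S)-1-[dimethyl(phenyl)silyl]-5-methyl-3-oxabicyclo[3.1.0]hexan-2-one | O=C1OC[C@]2(C)C[C@]12[Si](C)(C)c1ccccc1
F5 | step 7 | (8R,9S)-8-ethenyl-9-(hydroxymethyl)-7,9-dimethyl-1,4-dioxaspiro[4.5]dec-6-en-8-ol | OC[C@]1(C)CC2(OCCO2)C=C(C)[C@]1(O)C=C
F6 | step 7 | [(8R,9S)-8-ethenyl-8-hydroxy-7,9-dimethyl-1,4-dioxaspiro[4.5]dec-6-en-9-yl]methyl methyl (3R)-3-hydroxy-3-methylpentanedioate | COC(=O)C[C@@](C)(O)CC(=O)OC[C@]1(C)CC2(OCCO2)C=C(C)[C@]1(O)C=C
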